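**Plan**
- Retrosynthesis: remove the C18 benzoate and close the 6α-OH/C18-OH pair to an 18,6α-lactone; cut C12–C13 (Negishi coupling with a Z-3-iodobut-2-enoate); trace C8=C17 and the C7 methylene back to a C7 ketone; then cut ring A at C3–C4 and C1–C10, which leaves 1,3-dibromopropane and a flat 7-hydroxybenzofuran-2(3H)-one.
- Enabling feature: C18 and O6 sit on C4 and C6, the two neighbours of C5, so they can be tied as the lactone ring of a benzofuranone whose benzene ring is ring B. This makes C4 an enolate carbon; a helper phenol oxygen at C7 (para to C10) makes C10 a carbon nucleophile, so C1–C3 can bridge C4 and C10 with loss of aromaticity.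
- Forward order: arene (ring B) → lactone ring (Claisen rearrangement, ozonolysis) → ring A by dearomative [3+3] annulation → saturation of ring B → C8 methylenation and removal of the C7 oxygen → side chain → lactone reduction → benzoate.
- Stereochemistry: C4 from a chiral ammonium phase-transfer catalyst; C10 relayed from C4 by the tether; C5 and C9 by hydrogen delivery to the α face; C6 by equilibration inside the lactone; 13Z from a stereoretentive coupling of a Z-vinyl iodide. The target is (4R,5R,6S,9S,10R,13Z).

Key step: step 9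

Remark: labdane locants and α/β (C20 on C10 = β; C18 = 4α carbon, C19 = 4β methyl) are used for all ring-fused compounds; the cinchonidinium salt of step 9 is assumed to be the pseudo-enantiomer that gives the 3R lactone, its cinchoninium analogue being the catalyst for the opposite sense.

Step 1
Reactants: 1 2-methoxy-5-methylphenol
Product: 2 4-bromo-2-methoxy-5-methylphenol
Conditions: N-bromosuccinimide, MeCN, 0 °C
Reagents that add atoms: N-bromosuccinimide, O=C1CCC(=O)N1Br
Why: Electrophilic aromatic bromination; the free hydroxyl directs para and that position is also ortho to the methyl group, so the carbon that becomes C9 should be brominated selectively.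

Step 2
Reactants: 2 4-bromo-2-methoxy-5-methylphenol; 3 (E)-1-bromobut-2-ene
Product: 4 1-bromo-4-[(E)-but-2-en-1-yloxy]-5-methoxy-2-methylbenzene
Conditions: K2CO3, acetone, reflux
Reagents that add atoms: none
Why: Williamson ether synthesis; the phenolate displaces the primary allylic bromide in an SN2 reaction.

Step 3
Reactants: 4 1-bromo-4-[(E)-but-2-en-1-yloxy]-5-methoxy-2-methylbenzene; 5 oxirane
Product: 7 2-{4-[(E)-but-2-en-1-yloxy]-5-methoxy-2-methylphenyl}ethanol, via aryllithium 6 (not isolated)
Conditions: n-BuLi, THF, −78 °C; then oxirane, −78 → 0 °C; then H2O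
Reagents that add atoms: none
Why: Bromine–lithium exchange, which is faster than any attack on the allyl ether at −78 °C, followed by ring opening of the epoxide by the aryllithium to give the C11–C12 unit.

Step 4
Reactants: 7 2-{4-[(E)-but-2-en-1-yloxy]-5-methoxy-2-methylphenyl}ethanol
Product: 8 1-[(E)-but-2-en-1-yloxy]-4-(2-chloroethyl)-2-methoxy-5-methylbenzene
Conditions: PPh3, N-chlorosuccinimide, THF, 0 → 23 °C
Reagents that add atoms: N-chlorosuccinimide, O=C1CCC(=O)N1Cl
Why: Appel-type chlorination through the alkoxyphosphonium salt under neutral conditions that spare the acid-labile crotyl ether; the chloride is an inert handle for the later side chain.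

Step 5
Reactants: 8 1-[(E)-but-2-en-1-yloxy]-4-(2-chloroethyl)-2-methoxy-5-methylbenzene
Product: 9 2-(but-3-en-2-yl)-4-(2-chloroethyl)-6-methoxy-3-methylphenol (racemic)
Conditions: 1,2-dichlorobenzene, 180 °C
Reagents that add atoms: none
Why: Aromatic Claisen rearrangement; the [3,3] shift can only reach the one free ortho position (between OH and the methyl group), and the new benzylic stereocentre is racemic but is erased by enolisation in step 9.

Step 6
Reactants: 9 2-(but-3-en-2-yl)-4-(2-chloroethyl)-6-methoxy-3-methylphenol (racemic)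
Product: 12 5-(2-chloroethyl)-7-methoxy-3,4-dimethyl-2,3-dihydro-1-benzofuran-2-ol (diastereomer mixture), via ozonide 10 (not isolated), via hydroxy aldehyde 11 (not isolated)
Conditions: O3 (dosed to the alkene), CH2Cl2, −78 °C; then PPh3, −78 → 23 °C
Reagents that add atoms: ozone, [O-][O+]=O
Why: Ozonolysis with reductive work-up; the terminal alkene reacts faster than the arene at −78 °C and the aldehyde closes on the neighbouring phenol to the five-membered lactol.

Step 7
Reactants: 12 5-(2-chloroethyl)-7-methoxy-3,4-dimethyl-2,3-dihydro-1-benzofuran-2-ol (diastereomer mixture)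
Product: 13 5-(2-chloroethyl)-7-methoxy-3,4-dimethyl-1-benzofuran-2(3H)-one (racemic)
Conditions: n-Pr4N[RuO4] (5 mol %), N-methylmorpholine N-oxide, 4 Å molecular sieves, CH2Cl2, 23 °C
Reagents that add atoms: none
Why: Perruthenate oxidation of a lactol to the lactone; no free phenol is present at this stage.

Step 8
Reactants: 13 5-(2-chloroethyl)-7-methoxy-3,4-dimethyl-1-benzofuran-2(3H)-one (racemic)
Product: 14 5-(2-chloroethyl)-7-hydroxy-3,4-dimethyl-1-benzofuran-2(3H)-one (racemic)
Conditions: BBr3, CH2Cl2, −78 → 0 °C; then H2O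
Reagents that add atoms: none
Why: Lewis-acid cleavage of the aryl methyl ether (bromide attacks the methyl group); the aryl lactone and the primary chloride should survive at low temperature.

Step 9
Reactants: 14 5-(2-chloroethyl)-7-hydroxy-3,4-dimethyl-1-benzofuran-2(3H)-one (racemic); 15 1,3-dibromopropane
Product: 17 (4R,10R)-12-chloro-7-oxo-13,14,15,16,17-pentanorlabda-5,8-dien-18,6-olide, via monoalkylated bromide 16 (not isolated)
Conditions: O-allyl-N-(9-anthracenylmethyl)cinchonidinium bromide (10 mol %), Cs2CO3 (1.1 equiv), 15 (1.1 equiv), toluene, −20 °C, argon; then Cs2CO3 (1.5 equiv), DMF, 50 °C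
Reagents that add atoms: none
Why: Proposed new method: under solid–liquid phase-transfer conditions the lactone C–H of 14 (its most acidic site) gives an aromatic 2-oxidobenzofuran enolate which, ion-paired with the chiral ammonium cation, is C-alkylated by one end of 15 in an SN2 step to give 16; warming with more base in DMF then lets the C7 phenolate attack the remaining CH2Br through its para carbon (C10), an alkylative dearomatisation that ends as the cross-conjugated dienone 17. The closest known reaction types are the chiral-ammonium phase-transfer alkylation of 3-substituted benzofuranones and oxindoles to quaternary centres and the intramolecular para-alkylation of phenolates to fused cyclohexadienones; their merger with a 1,3-dihalide as a dearomative [3+3] annulation has not been shown. Ring A closes in the second event by a 6-exo-tet displacement with the arene para carbon as nucleophile; the first event is intermolecular and closes no ring. The quaternary centre C4 is set by the catalyst, which shields one face of the planar enolate, and C10 follows from C4 because a three-carbon tether can only span C4 and C10 on one face of the flat benzofuranone, so the C19 and C20 methyl groups end cis. The step needs C- over O-alkylation and para over ortho attack: the phenol oxygen cannot reach the tether (a meta-bridged ring would result), the ortho carbon C6 carries the lactone oxygen and C8 is out of reach, so the para carbon is the only intramolecular nucleophile, and the near-stoichiometric dihalide limits intermolecular O-alkylation.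

Step 10
Reactants: 17 (4R,10R)-12-chloro-7-oxo-13,14,15,16,17-pentanorlabda-5,8-dien-18,6-olide
Product: 18 12-chloro-7-oxo-13,14,15,16,17-pentanorlabdan-18,6α-olide
Conditions: Mn(dpm)3 (10 mol %; dpm = 2,2,6,6-tetramethylheptane-3,5-dionate), PhSiH3, i-PrOH/CH2Cl2, 23 °C, argon; then DBU (cat.), 23 °C
Reagents that add atoms: none
Why: Metal-hydride hydrogen atom transfer conjugate reduction of both enone C=C bonds: hydrogen is delivered to C9 and to C5 from the α face, opposite the C20 methyl (and at C5 also the C19 methyl), which gives the 9β side chain and the trans ring fusion, while C6, α to the ketone, settles under DBU in the 6α-O configuration, the only one in which the lactone can bridge C4 and C6 of a chair–chair trans-decalin.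

Step 11
Reactants: 18 12-chloro-7-oxo-13,14,15,16,17-pentanorlabdan-18,6α-olide
Product: 19 12-chloro-7-oxo-13,14,15,16-tetranorlabd-8(17)-en-18,6α-olide
Conditions: paraformaldehyde, diisopropylammonium trifluoroacetate (1 equiv), CF3CO2H (10 mol %), THF, reflux
Reagents that add atoms: paraformaldehyde (as formaldehyde), C=O
Why: Mannich condensation–elimination (direct α-methylenation); C8 is the only α-carbon of the C7 ketone with two hydrogens, so the exocyclic methylene can form only there, and the mildly acidic medium leaves C6 and C9 in their stable configurations.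

Step 12
Reactants: 19 12-chloro-7-oxo-13,14,15,16-tetranorlabd-8(17)-en-18,6α-olide
Product: 20 12-chloro-7β-hydroxy-13,14,15,16-tetranorlabd-8(17)-en-18,6α-olide
Conditions: NaBH4, CeCl3·7H2O, MeOH, −78 °C
Reagents that add atoms: none
Why: Luche reduction; 1,2-attack on the enone carbonyl from the axial (α) direction should give mainly the equatorial 7β-alcohol, and either C7 epimer serves because this centre becomes CH2 in step 14.

Step 13
Reactants: 20 12-chloro-7β-hydroxy-13,14,15,16-tetranorlabd-8(17)-en-18,6α-olide
Product: 21 12-chloro-7β-(methoxycarbonyloxy)-13,14,15,16-tetranorlabd-8(17)-en-18,6α-olide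
Conditions: ClCO2Me, pyridine, DMAP (cat.), CH2Cl2, 0 °C
Reagents that add atoms: methyl chloroformate, COC(=O)Cl
Why: Acylation of the secondary allylic alcohol to an allylic carbonate, the leaving group for the palladium step.

Step 14
Reactants: 21 12-chloro-7β-(methoxycarbonyloxy)-13,14,15,16-tetranorlabd-8(17)-en-18,6α-olide
Product: 22 12-chloro-13,14,15,16-tetranorlabd-8(17)-en-18,6α-olide
Conditions: Pd(OAc)2 (5 mol %), n-Bu3P (20 mol %), HCO2NH4, 1,4-dioxane, 100 °C
Reagents that add atoms: none
Why: Tsuji hydrogenolysis of an allylic carbonate; zerovalent palladium ionises the C7–O bond to a π-allyl complex over C7–C8–C17, formate on palladium loses CO2 and the hydride is delivered to the more substituted terminus C7, which keeps the exocyclic C8=C17 alkene and removes the helper oxygen.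

Step 15
Reactants: 22 12-chloro-13,14,15,16-tetranorlabd-8(17)-en-18,6α-olide
Product: 23 12-iodo-13,14,15,16-tetranorlabd-8(17)-en-18,6α-olide
Conditions: NaI, butan-2-one, reflux
Reagents that add atoms: sodium iodide, [Na+].[I-]
Why: Finkelstein halide exchange at the unhindered primary carbon, driven by precipitation of NaCl.

Step 16
Reactants: 24 methyl but-2-ynoate
Product: 25 methyl (Z)-3-iodobut-2-enoate
Conditions: NaI, AcOH, 115 °C
Reagents that add atoms: sodium iodide, [Na+].[I-]
Why: Conjugate hydroiodination of an ynoate; anti addition of H and I places iodine cis to the ester, which fixes the Z geometry.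

Step 17
Reactants: 23 12-iodo-13,14,15,16-tetranorlabd-8(17)-en-18,6α-olide; 25 methyl (Z)-3-iodobut-2-enoate
Product: 27 (13Z)-6α-hydroxylabda-8(17),13-diene-15,18-dioic acid 18,6-lactone 15-methyl ester, via alkylzinc iodide 26 (not isolated)
Conditions: Zn dust (activated with Me3SiCl), LiCl, THF, 40 °C; then 25, Pd(PPh3)4 (5 mol %), THF, 50 °C
Reagents that add atoms: none
Why: Negishi coupling; zinc inserts into the primary C–I bond and the alkylzinc iodide couples with the vinyl iodide with retention of geometry, so the C12 chain ends cis to the ester (13Z), while lactone, ester and exocyclic alkene tolerate the organozinc.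

Step 18
Reactants: 27 (13Z)-6α-hydroxylabda-8(17),13-diene-15,18-dioic acid 18,6-lactone 15-methyl ester
Product: 28 (13Z)-6α-hydroxylabda-8(17),13-diene-15,18-dioic acid 18,6-lactone
Conditions: Me3SnOH, 1,2-dichloroethane, 80 °C; then 1 M HCl
Reagents that add atoms: trimethyltin hydroxide, C[Sn](C)(C)O
Why: Tin hydroxide ester cleavage; the methyl ester is hydrolysed under near-neutral conditions that should leave the hindered lactone (carbonyl on quaternary C4) and the Z alkene untouched.

Step 19
Reactants: 28 (13Z)-6α-hydroxylabda-8(17),13-diene-15,18-dioic acid 18,6-lactone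
Product: 29 (13Z)-6α,18-dihydroxylabda-8(17),13-dien-15-oic acid
Conditions: LiBHEt3 (5 equiv), THF, 0 → 23 °C; then H2O, dilute HCl
Reagents that add atoms: none
Why: Hydride reduction of the lactone; the acid is first converted to its lithium carboxylate, which the borohydride does not reduce, and the lactone opens to the C18 primary alcohol and the 6α-alcohol without touching any stereocentre.

Step 20
Reactants: 29 (13Z)-6α,18-dihydroxylabda-8(17),13-dien-15-oic acid; 30 benzoyl chloride
Product: 32 (13Z)-18-benzoyloxy-6α-hydroxylabda-8(17),13-dien-15-oic acid, via mixed anhydride 31 (not isolated)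
Conditions: 30 (2.2 equiv), pyridine, CH2Cl2, −20 °C; then H2O/THF, NaHCO3, 23 °C; acidify
Reagents that add atoms: none
Why: Chemoselective acylation; the primary C18 hydroxyl is benzoylated much faster than the hindered secondary 6α-hydroxyl, and the carboxylic acid is tied up as the mixed anhydride 31, which the aqueous stage hydrolyses.

**Compound list**
1 | 2-methoxy-5-methylphenol | COc1ccc(C)cc1O | starting material
2 | 4-bromo-2-methoxy-5-methylphenol | COc1cc(Br)c(C)cc1O | intermediate
3 | (E)-1-bromobut-2-ene | C/C=C/CBr | starting material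
4 | 1-bromo-4-[(E)-but-2-en-1-yloxy]-5-methoxy-2-methylbenzene | COc1cc(Br)c(C)cc1OC/C=C/C | intermediate
5 | oxirane | C1CO1 | starting material
6 | {4-[(E)-but-2-en-1-yloxy]-5-methoxy-2-methylphenyl}lithium | COc1cc([Li])c(C)cc1OC/C=C/C | intermediate
7 | 2-{4-[(E)-but-2-en-1-yloxy]-5-methoxy-2-methylphenyl}ethanol | COc1cc(CCO)c(C)cc1OC/C=C/C | intermediate
8 | 1-[(E)-but-2-en-1-yloxy]-4-(2-chloroethyl)-2-methoxy-5-methylbenzene | COc1cc(CCCl)c(C)cc1OC/C=C/C | intermediate
9 | 2-(but-3-en-2-yl)-4-(2-chloroethyl)-6-methoxy-3-methylphenol (racemic) | COc1cc(CCCl)c(C)c(C(C)C=C)c1O | intermediate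
10 | 3-{1-[3-(2-chloroethyl)-6-hydroxy-5-methoxy-2-methylphenyl]ethyl}-1,2,4-trioxolane | COc1cc(CCCl)c(C)c(C(C)C2OCOO2)c1O | intermediate
11 | 2-[3-(2-chloroethyl)-6-hydroxy-5-methoxy-2-methylphenyl]propanal | COc1cc(CCCl)c(C)c(C(C)C=O)c1O | intermediate
12 | 5-(2-chloroethyl)-7-methoxy-3,4-dimethyl-2,3-dihydro-1-benzofuran-2-ol (diastereomer mixture) | COc1cc(CCCl)c(C)c2C(C)C(O)Oc12 | intermediate
13 | 5-(2-chloroethyl)-7-methoxy-3,4-dimethyl-1-benzofuran-2(3H)-one (racemic) | COc1cc(CCCl)c(C)c2C(C)C(=O)Oc12 | intermediate
14 | 5-(2-chloroethyl)-7-hydroxy-3,4-dimethyl-1-benzofuran-2(3H)-one (racemic) | Oc1cc(CCCl)c(C)c2C(C)C(=O)Oc12 | intermediate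
15 | 1,3-dibromopropane | BrCCCBr | starting material
16 | (3R)-3-(3-bromopropyl)-5-(2-chloroethyl)-7-hydroxy-3,4-dimethyl-1-benzofuran-2(3H)-one | C[C@]1(CCCBr)C(=O)Oc2c(O)cc(CCCl)c(C)c21 | intermediate
17 | (4R,10R)-12-chloro-7-oxo-13,14,15,16,17-pentanorlabda-5,8-dien-18,6-olide | O=C1C=C(CCCl)[C@@]2(C)CCC[C@@]3(C)C(=O)OC1=C23 | intermediate
18 | 12-chloro-7-oxo-13,14,15,16,17-pentanorlabdan-18,6α-olide | O=C1C[C@H](CCCl)[C@@]2(C)CCC[C@@]3(C)C(=O)O[C@@H]1[C@H]23 | intermediate
19 | 12-chloro-7-oxo-13,14,15,16-tetranorlabd-8(17)-en-18,6α-olide | O=C1C(=C)[C@H](CCCl)[C@@]2(C)CCC[C@@]3(C)C(=O)O[C@@H]1[C@H]23 | intermediate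
20 | 12-chloro-7β-hydroxy-13,14,15,16-tetranorlabd-8(17)-en-18,6α-olide | O[C@@H]1C(=C)[C@H](CCCl)[C@@]2(C)CCC[C@@]3(C)C(=O)O[C@@H]1[C@H]23 | intermediate
21 | 12-chloro-7β-(methoxycarbonyloxy)-13,14,15,16-tetranorlabd-8(17)-en-18,6α-olide | COC(=O)O[C@@H]1C(=C)[C@H](CCCl)[C@@]2(C)CCC[C@@]3(C)C(=O)O[C@@H]1[C@H]23 | intermediate
22 | 12-chloro-13,14,15,16-tetranorlabd-8(17)-en-18,6α-olide | C1C(=C)[C@H](CCCl)[C@@]2(C)CCC[C@@]3(C)C(=O)O[C@@H]1[C@H]23 | intermediate
23 | 12-iodo-13,14,15,16-tetranorlabd-8(17)-en-18,6α-olide | C1C(=C)[C@H](CCI)[C@@]2(C)CCC[C@@]3(C)C(=O)O[C@@H]1[C@H]23 | intermediate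
24 | methyl but-2-ynoate | CC#CC(=O)OC | starting material
25 | methyl (Z)-3-iodobut-2-enoate | C/C(I)=C/C(=O)OC | intermediate
26 | (13,14,15,16-tetranorlabd-8(17)-en-18,6α-olid-12-yl)zinc iodide | C1C(=C)[C@H](CC[Zn]I)[C@@]2(C)CCC[C@@]3(C)C(=O)O[C@@H]1[C@H]23 | intermediate
27 | (13Z)-6α-hydroxylabda-8(17),13-diene-15,18-dioic acid 18,6-lactone 15-methyl ester | C1C(=C)[C@H](CC/C(C)=C\C(=O)OC)[C@@]2(C)CCC[C@@]3(C)C(=O)O[C@@H]1[C@H]23 | intermediate
28 | (13Z)-6α-hydroxylabda-8(17),13-diene-15,18-dioic acid 18,6-lactone | C1C(=C)[C@H](CC/C(C)=C\C(=O)O)[C@@]2(C)CCC[C@@]3(C)C(=O)O[C@@H]1[C@H]23 | intermediate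
29 | (13Z)-6α,18-dihydroxylabda-8(17),13-dien-15-oic acid | C=C1C[C@H](O)[C@H]2[C@](C)(CO)CCC[C@]2(C)[C@H]1CC/C(C)=C\C(=O)O | intermediate
30 | benzoyl chloride | O=C(Cl)c1ccccc1 | starting material
31 | benzoic (13Z)-18-benzoyloxy-6α-hydroxylabda-8(17),13-dien-15-oic anhydride | C=C1C[C@H](O)[C@H]2[C@](C)(COC(=O)c3ccccc3)CCC[C@]2(C)[C@H]1CC/C(C)=C\C(=O)OC(=O)c1ccccc1 | intermediate
32 | (13Z)-18-benzoyloxy-6α-hydroxylabda-8(17),13-dien-15-oic acid (4R,5R,6S,9S,10R) | C=C1C[C@H](O)[C@H]2[C@](C)(COC(=O)c3ccccc3)CCC[C@]2(C)[C@H]1CC/C(C)=C\C(=O)O | target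

**Step count**
Total: 20 steps. Longest linear sequence: 19 steps (steps 1–15 and 17–20; step 16 is a one-step branch).

**Steps most likely to fail**

Step 9. The enantiofacial discrimination in the intermolecular C-alkylation may be insufficient, or intermolecular O-alkylation and acyl transfer to the phenolate may outrun the dearomatising ring closure. The fallback separates the two bond formations, uses known reaction types and keeps the phenol masked while the quaternary centre is made. It sets out from 13: palladium-catalysed asymmetric allylic alkylation (Pd2(dba)3, (1R,2R)- or (1S,2S)-N,N′-bis[2-(diphenylphosphino)benzoyl]cyclohexane-1,2-diamine, allyl methyl carbonate, toluene) should give (3R)-3-allyl-5-(2-chloroethyl)-7-methoxy-3,4-dimethyl-1-benzofuran-2(3H)-one F1. Hydroboration with 9-BBN and oxidation with NaBO3·4H2O gives (3R)-5-(2-chloroethyl)-3-(3-hydroxypropyl)-7-methoxy-3,4-dimethyl-1-benzofuran-2(3H)-one F2, and CBr4/PPh3 gives (3R)-3-(3-bromopropyl)-5-(2-chloroethyl)-7-methoxy-3,4-dimethyl-1-benzofuran-2(3H)-one F3. BBr3 then frees the phenol to give 16, now isolated, and Cs2CO3 in DMF at 50 °C closes ring A by phenolate para-alkylation; the fallback comes back to the route at 17.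

Step 10. Hydrogen atom transfer to the shielded C5 (between two quaternary carbons) may be slow or incomplete, or hydrogen delivery at C9 may show poor facial selectivity. The fallback sets out from 17: H2 over Pd/C in EtOAc should saturate only the accessible trisubstituted C8=C9 bond from the α face to give 12-chloro-7-oxo-13,14,15,16,17-pentanorlabd-5-en-18,6-olide F4. A dissolving-metal (Birch-type) enone reduction (Li, two equivalents to spare the C–Cl bond and the lactone, NH3/THF, t-BuOH, −78 °C, NH4Cl quench), which is insensitive to steric shielding, then places H5 with trans ring fusion; after protonation and equilibration at C6 the fallback comes back to the route at 18.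

Step 14. The hydride may be delivered to the exocyclic terminus C17 (endocyclic alkene between C7 and C8), or β-hydride elimination may give a diene. The fallback replaces the π-allyl palladium chemistry by a sigmatropic reduction. It sets out from 20: Ph3SiOReO3-catalysed 1,3-transposition of the allylic alcohol (Et2O, 0 °C) should give 12-chloro-17-hydroxy-13,14,15,16-tetranorlabd-7-en-18,6α-olide F5. A Mitsunobu reaction with 2-nitrobenzenesulfonylhydrazide (PPh3, DEAD, THF, −30 → 23 °C) gives an allylic diazene that loses N2 in a retro-ene step, placing hydrogen on C7 and the double bond at C8=C17; the fallback comes back to the route at 22.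

**Further compounds**
F1 | step 9 | (3R)-3-allyl-5-(2-chloroethyl)-7-methoxy-3,4-dimethyl-1-benzofuran-2(3H)-one | C=CC[C@@]1(C)C(=O)Oc2c(OC)cc(CCCl)c(C)c21
F2 | step 9 | (3R)-5-(2-chloroethyl)-3-(3-hydroxypropyl)-7-methoxy-3,4-dimethyl-1-benzofuran-2(3H)-one | OCCC[C@@]1(C)C(=O)Oc2c(OC)cc(CCCl)c(C)c21
F3 | step 9 | (3R)-3-(3-bromopropyl)-5-(2-chloroethyl)-7-methoxy-3,4-dimethyl-1-benzofuran-2(3H)-one | BrCCC[C@@]1(C)C(=O)Oc2c(OC)cc(CCCl)c(C)c21
F4 | step 10 | 12-chloro-7-oxo-13,14,15,16,17-pentanorlabd-5-en-18,6-olide | O=C1C[C@H](CCCl)[C@@]2(C)CCC[C@@]3(C)C(=O)OC1=C23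
F5 | step 14 | 12-chloro-17-hydroxy-13,14,15,16-tetranorlabd-7-en-18,6α-olide | C1=C(CO)[C@H](CCCl)[C@@]2(C)CCC[C@@]3(C)C(=O)O[C@@H]1[C@H]23
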